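## Retrosynthetic overview
1. Acetate ⇒ threo alcohol ⇒ (8R) α-aryloxy aryl ketone. C7 is set last by Felkin–Anh hydride delivery under the control of C8.
2. Ketone ⇒ C1–C7 disconnection into the 3,4,5-trimethoxyphenyl Grignard reagent (fragment A, from the aryl bromide) and an (R)-2-aryloxy Weinreb amide (fragment B). This acylation is the late fragment union.
3. Fragment B ⇒ C8–O bond by Mitsunobu inversion of the (S)-lactic Weinreb amide with syringaldehyde, then E-selective Takai–Utimoto ethylidenation of the formyl group with 1,1-diiodoethane.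
4. Fragment A ⇒ resorcinol (O-methylation, directed lithiation/borylation/oxidation, para-bromination, O-methylation). Syringaldehyde ⇒ p-cresol (bromination/hydrolysis, copper-catalysed methoxylation).
5. No ring is formed: ring A comes in with resorcinol and ring B with p-cresol.

Assumption: the SMILES is read as (7R,8R), the threo series, where C7 is the acetoxy-bearing benzylic carbon, C8 the aryloxy-bearing carbon, ring A the trimethoxyphenyl ring and ring B the dimethoxy-propenylphenoxy ring.

## Route

Step 1
Reactants: 1 resorcinol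
Product: 2 1,3-dimethoxybenzene
Conditions: MeI, K2CO3, acetone, reflux
Reagents that add atoms: iodomethane, CI
Why: Williamson ether synthesis, in which both phenoxides formed by K2CO3 are methylated by MeI in SN2 reactions.

Step 2
Reactants: 2 1,3-dimethoxybenzene
Product: 5 2,6-dimethoxyphenol, via 2,6-dimethoxyphenyllithium 3 (not isolated), via dimethyl 2,6-dimethoxyphenylboronate 4 (not isolated)
Conditions: n-BuLi, THF, 0 °C → rt; B(OMe)3, −78 °C → rt; AcOH, 30% H2O2, 0 °C → rt
Reagents that add atoms: hydrogen peroxide, OO (phenol oxygen); n-butyllithium, [Li]CCCC (Li held only in 3); trimethyl borate, COB(OC)OC (boron unit held only in 4)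
Why: Directed ortho-metalation, in which the two methoxy groups jointly steer n-BuLi to C2, and borylation followed by peroxide oxidation (aryl shift from boron to oxygen) places the hydroxyl exactly there.

Step 3
Reactants: 5 2,6-dimethoxyphenol
Product: 6 4-bromo-2,6-dimethoxyphenol
Conditions: NBS, NaH (cat.), CHCl3–MeOH (100:1), −45 °C, then reflux
Reagents that add atoms: N-bromosuccinimide, O=C1CCC(=O)N1Br
Why: Electrophilic aromatic bromination through the phenoxide, whose para carbon is its only free ortho/para site, so that at low temperature C4 outruns the methoxy-activated C3/C5.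

Step 4
Reactants: 6 4-bromo-2,6-dimethoxyphenol
Product: 7 5-bromo-1,2,3-trimethoxybenzene (fragment A)
Conditions: MeI, K2CO3, acetone, reflux
Reagents that add atoms: iodomethane, CI
Why: Williamson ether synthesis on the hindered but acidic phenol, with the aryl bromide inert under these conditions.

Step 5
Reactants: 8 ethyl (S)-lactate
Product: 9 (S)-2-hydroxy-N-methoxy-N-methylpropanamide
Conditions: MeNHOMe·HCl, i-PrMgCl, THF, −20 → 0 °C; aq. NH4Cl
Reagents that add atoms: N,O-dimethylhydroxylamine hydrochloride, CNOC.Cl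
Why: Weinreb amide formation by aminolysis of the ester with the magnesium amide made in the flask, and the stereocentre stays (S) because the magnesium alkoxide formed first disfavours enolisation at low temperature.

Step 6
Reactants: 10 p-cresol
Product: 13 3,5-dibromo-4-hydroxybenzaldehyde, via 2,6-dibromo-4-methylphenol 11 (not isolated), via 2,6-dibromo-4-(dibromomethyl)phenol 12 (not isolated)
Conditions: Br2 (2 equiv), o-dichlorobenzene, 35 °C; Br2 (2 equiv), 150–160 °C; H2O, 100 °C
Reagents that add atoms: bromine, BrBr; water, O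
Why: Electrophilic ortho-dibromination (para position blocked), thermal benzylic bromination to the benzal bromide and hydrolysis of the gem-dibromide, assisted by the para-hydroxyl group, give the aldehyde in one pot.

Step 7
Reactants: 13 3,5-dibromo-4-hydroxybenzaldehyde
Product: 14 syringaldehyde (4-hydroxy-3,5-dimethoxybenzaldehyde)
Conditions: NaOMe, CuCl (cat.), DMF–MeOH, 115 °C; aq. HCl
Reagents that add atoms: sodium methoxide, [Na+].[O-]C
Why: Copper-catalysed Ullmann-type methoxylation replaces both aryl bromides, while the phenoxide present under the conditions deactivates the formyl group toward methoxide.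

Step 8
Reactants: 14 syringaldehyde; 9 (S)-2-hydroxy-N-methoxy-N-methylpropanamide
Product: 15 (R)-2-(4-formyl-2,6-dimethoxyphenoxy)-N-methoxy-N-methylpropanamide
Conditions: PPh3, DIAD, THF, 0 °C → rt
Reagents that add atoms: none
Why: Mitsunobu reaction, in which the acidic phenol (pKa about 7) displaces the oxyphosphonium group of 9 in an SN2 reaction with clean inversion, turning the (S) carbinol into the (R) aryl ether that becomes C8.

Step 9
Reactants: 15 (R)-2-(4-formyl-2,6-dimethoxyphenoxy)-N-methoxy-N-methylpropanamide; 16 1,1-diiodoethane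
Product: 18 (R)-2-[2,6-dimethoxy-4-((E)-prop-1-enyl)phenoxy]-N-methoxy-N-methylpropanamide (fragment B), via 1,1-bis(dichlorochromio)ethane 17 (not isolated)
Conditions: CrCl2 (8 equiv), 16 (2 equiv), THF, rt; H2O
Reagents that add atoms: chromium dichloride, Cl[Cr]Cl (Cr held only in 17)
Why: Takai–Utimoto olefination, in which divalent chromium reduces 16 to the gem-dichromium reagent that adds only to the aldehyde and eliminates from the less crowded adduct to the E-alkene (about 95:5, with the Z isomer removed on AgNO3-doped silica) under non-basic conditions that leave C8 and the amide untouched.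

Step 10
Reactants: 7 5-bromo-1,2,3-trimethoxybenzene; 18 (R)-2-[2,6-dimethoxy-4-((E)-prop-1-enyl)phenoxy]-N-methoxy-N-methylpropanamide
Product: 21 (R)-2-[2,6-dimethoxy-4-((E)-prop-1-enyl)phenoxy]-1-(3,4,5-trimethoxyphenyl)propan-1-one, via 3,4,5-trimethoxyphenylmagnesium bromide 19 (not isolated), via tetrahedral bromomagnesium hemiaminal 20 (not isolated)
Conditions: 7, Mg, I2 (cat.), THF, reflux; then 18, THF, 0 °C; cold aq. NH4Cl
Reagents that add atoms: magnesium, [Mg] (held only in 19 and 20)
Why: Weinreb ketone synthesis, in which the chelated tetrahedral adduct survives until the quench, so there is no over-addition, the enolisable ketone never meets the Grignard reagent, and C8 stays (R).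

Step 11
Reactants: 21 (R)-2-[2,6-dimethoxy-4-((E)-prop-1-enyl)phenoxy]-1-(3,4,5-trimethoxyphenyl)propan-1-one
Product: 22 (1R,2R)-2-[2,6-dimethoxy-4-((E)-prop-1-enyl)phenoxy]-1-(3,4,5-trimethoxyphenyl)propan-1-ol (threo alcohol)
Conditions: KBH(s-Bu)3, THF, −78 °C; aq. NaOH, 30% H2O2, 0 °C
Reagents that add atoms: none
Why: Polar Felkin–Anh reduction, in which the bulky hydride with a poorly chelating potassium counter-ion attacks anti to the C8–OAr bond and past the C8–H, converting the (8R) ketone into the (7R,8R) threo alcohol, with the minor erythro isomer removed by chromatography.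

Step 12
Reactants: 22 (1R,2R)-2-[2,6-dimethoxy-4-((E)-prop-1-enyl)phenoxy]-1-(3,4,5-trimethoxyphenyl)propan-1-ol
Product: 23 (1R,2R)-2-[2,6-dimethoxy-4-((E)-prop-1-enyl)phenoxy]-1-(3,4,5-trimethoxyphenyl)propyl acetate (NP-024268)
Conditions: Ac2O, pyridine, DMAP (cat.), CH2Cl2, rt
Reagents that add atoms: acetic anhydride, CC(=O)OC(C)=O
Why: DMAP-catalysed O-acylation takes place at oxygen only, so the C7–O bond is not broken and both stereocentres are retained.

## Compound list
1 | resorcinol | Oc1cccc(O)c1 | starting material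
2 | 1,3-dimethoxybenzene | COc1cccc(OC)c1 | intermediate
3 | 2,6-dimethoxyphenyllithium (not isolated) | [Li]c1c(OC)cccc1OC | intermediate
4 | dimethyl 2,6-dimethoxyphenylboronate (not isolated) | COB(OC)c1c(OC)cccc1OC | intermediate
5 | 2,6-dimethoxyphenol | COc1cccc(OC)c1O | intermediate
6 | 4-bromo-2,6-dimethoxyphenol | COc1cc(Br)cc(OC)c1O | intermediate
7 | 5-bromo-1,2,3-trimethoxybenzene (fragment A) | COc1cc(Br)cc(OC)c1OC | intermediate
8 | ethyl (S)-lactate | C[C@H](O)C(=O)OCC | starting material
9 | (S)-2-hydroxy-N-methoxy-N-methylpropanamide | C[C@H](O)C(=O)N(C)OC | intermediate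
10 | p-cresol | Cc1ccc(O)cc1 | starting material
11 | 2,6-dibromo-4-methylphenol (not isolated) | Cc1cc(Br)c(O)c(Br)c1 | intermediate
12 | 2,6-dibromo-4-(dibromomethyl)phenol (not isolated) | BrC(Br)c1cc(Br)c(O)c(Br)c1 | intermediate
13 | 3,5-dibromo-4-hydroxybenzaldehyde | O=Cc1cc(Br)c(O)c(Br)c1 | intermediate
14 | syringaldehyde | COc1cc(C=O)cc(OC)c1O | intermediate
15 | (R)-2-(4-formyl-2,6-dimethoxyphenoxy)-N-methoxy-N-methylpropanamide | COc1cc(C=O)cc(OC)c1O[C@H](C)C(=O)N(C)OC | intermediate
16 | 1,1-diiodoethane | CC(I)I | starting material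
17 | 1,1-bis(dichlorochromio)ethane (not isolated) | CC([Cr](Cl)Cl)[Cr](Cl)Cl | intermediate
18 | (R)-2-[2,6-dimethoxy-4-((E)-prop-1-enyl)phenoxy]-N-methoxy-N-methylpropanamide (fragment B) | C/C=C/c1cc(OC)c(O[C@H](C)C(=O)N(C)OC)c(OC)c1 | intermediate
19 | 3,4,5-trimethoxyphenylmagnesium bromide (not isolated) | COc1cc([Mg]Br)cc(OC)c1OC | intermediate
20 | tetrahedral bromomagnesium hemiaminal, C8 (R), hemiaminal carbon undefined (not isolated) | C/C=C/c1cc(OC)c(O[C@H](C)C(O[Mg]Br)(N(C)OC)c2cc(OC)c(OC)c(OC)c2)c(OC)c1 | intermediate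
21 | (R)-2-[2,6-dimethoxy-4-((E)-prop-1-enyl)phenoxy]-1-(3,4,5-trimethoxyphenyl)propan-1-one | C/C=C/c1cc(OC)c(O[C@H](C)C(=O)c2cc(OC)c(OC)c(OC)c2)c(OC)c1 | intermediate
22 | (1R,2R)-2-[2,6-dimethoxy-4-((E)-prop-1-enyl)phenoxy]-1-(3,4,5-trimethoxyphenyl)propan-1-ol | C/C=C/c1cc(OC)c(O[C@H](C)[C@H](O)c2cc(OC)c(OC)c(OC)c2)c(OC)c1 | intermediate
23 | (1R,2R)-2-[2,6-dimethoxy-4-((E)-prop-1-enyl)phenoxy]-1-(3,4,5-trimethoxyphenyl)propyl acetate | C/C=C/c1cc(OC)c(O[C@H](C)[C@H](OC(C)=O)c2cc(OC)c(OC)c(OC)c2)c(OC)c1 | target

## Step count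
Total step count: 12.
Longest linear sequence: 7 steps, either steps 1–4 then 10–12, or steps 6–9 then 10–12.

## Steps most likely to fail

**Step 8.** This is a Mitsunobu etherification of a doubly ortho-substituted phenol with an α-hydroxy amide. It may stall or divert to alkylation of the hydrazide. The fallback sets out from 8 (also using 14 and 16) and comes back at 18. It makes the C8–O bond by sulfonate displacement on the more reactive ester and installs the amide afterwards. Compound 8 is converted with Tf2O/2,6-lutidine (CH2Cl2, −78 °C) into ethyl (S)-2-(trifluoromethylsulfonyloxy)propanoate F1. The potassium phenoxide of 14 (K2CO3, MeCN, 0 °C) displaces triflate in an SN2 reaction with inversion to give ethyl (R)-2-(4-formyl-2,6-dimethoxyphenoxy)propanoate F2. Ethylidenation with 16 and CrCl2 in THF gives ethyl (R)-2-[2,6-dimethoxy-4-((E)-prop-1-enyl)phenoxy]propanoate F3. Aminolysis with MeNHOMe·HCl/i-PrMgCl (THF, −20 °C) then delivers 18.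

**Step 9.** The chromium ethylidenation carries three risks: the E/Z ratio, pinacol coupling of the aryl aldehyde, and attack of divalent chromium on the N–O bond. The fallback sets out from 5 and comes back at 18. It builds the propenyl group by rearrangement and isomerisation before the ether bond is made. Compound 5 is alkylated with allyl bromide (K2CO3, acetone, reflux) to allyl 2,6-dimethoxyphenyl ether F4. Thermal para-Claisen rearrangement (N,N-diethylaniline, 200 °C) gives 4-allyl-2,6-dimethoxyphenol F5. Double-bond migration with RuHCl(CO)(PPh3)3 (cat., toluene, 80 °C) gives the conjugated (E)-2,6-dimethoxy-4-(prop-1-enyl)phenol F6. A Mitsunobu reaction of this phenol with 9 (PPh3, DIAD, THF) gives 18 with inversion.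

**Step 11.** The threo selectivity of the hydride reduction is at risk, because chelation by the aryloxy and methoxy oxygens would favour erythro. The fallback sets out from 21 and comes back at 23. It accepts the chelate pathway and corrects C7 by inversion. Zn(BH4)2 (Et2O, −30 °C) reduces 21 through the Cram chelate to the erythro alcohol (1S,2R)-2-[2,6-dimethoxy-4-((E)-prop-1-enyl)phenoxy]-1-(3,4,5-trimethoxyphenyl)propan-1-ol F7. A Mitsunobu reaction with acetic acid (PPh3, DIAD, toluene, 0 °C) inverts C7 and installs the acetate in the same operation, giving 23 directly.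

## Further compounds
F1 | step 8 | ethyl (S)-2-(trifluoromethylsulfonyloxy)propanoate | C[C@H](OS(=O)(=O)C(F)(F)F)C(=O)OCC
F2 | step 8 | ethyl (R)-2-(4-formyl-2,6-dimethoxyphenoxy)propanoate | COc1cc(C=O)cc(OC)c1O[C@H](C)C(=O)OCC
F3 | step 8 | ethyl (R)-2-[2,6-dimethoxy-4-((E)-prop-1-enyl)phenoxy]propanoate | C/C=C/c1cc(OC)c(O[C@H](C)C(=O)OCC)c(OC)c1
F4 | step 9 | allyl 2,6-dimethoxyphenyl ether | C=CCOc1c(OC)cccc1OC
F5 | step 9 | 4-allyl-2,6-dimethoxyphenol | C=CCc1cc(OC)c(O)c(OC)c1
F6 | step 9 | (E)-2,6-dimethoxy-4-(prop-1-enyl)phenol | C/C=C/c1cc(OC)c(O)c(OC)c1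
F7 | step 11 | (1S,2R)-2-[2,6-dimethoxy-4-((E)-prop-1-enyl)phenoxy]-1-(3,4,5-trimethoxyphenyl)propan-1-ol | C/C=C/c1cc(OC)c(O[C@H](C)[C@@H](O)c2cc(OC)c(OC)c(OC)c2)c(OC)c1
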